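Rings A and B of the target are the same ent-5-O-caffeoylquinate, joined by an ester from C7 of ring A to the tertiary O1' of ring B, so one monomer serves twice. Each cyclohexane is cut at C3–C4, the bond between the two cis carbinol carbons whose neighbour O5 sits on the opposite face. An SmI2 pinacol coupling of the C3 and C4 aldehydes remakes this bond, closes the carbocycle and sets both carbinol centres at once. The precursor is an open-chain dialdehyde with only two skeletal stereocentres. Quaternary C1 is held with O1 and C7 in a pivalaldehyde dioxolanone made from D-malic acid. Silyloxy-bearing C5 is set by catalytic asymmetric alkenylation.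

Key step: step 7

Remarks on the chemistry
- Numbering: C1 is the quaternary carbon (O1, carboxyl C7), C3 and C4 carry the cis-diol, and C5 carries the caffeoyloxy group. Primes mark ring B.
- Configuration: both rings of the target decode identically. O1, O3 and O4 lie on one face, O5 and C7 on the other, and C5 is S, which is the antipode of natural 5-O-caffeoylquinate. (R)-Malic acid supplies this C1 by retentive allylation. Its CH2 becomes C6, its side-chain carboxyl carbon becomes C5, and the allyl group becomes C2–C3.
- Design: O1 and C7 stay in the acetal through the ring closure.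
  - This saves an ester opening and a tertiary silylation.
  - It avoids a gamma-hydroxy ester that would lactonise (O5 onto C7).
  - It releases a free acid afterwards. That acid becomes either the acyl donor or a tert-butyl ester that falls in the final acid step. A simple alkyl ester at C7' could not be cleaved beside three other esters.
- Both caffeates are put on after the hindered ester bond is made.
- Assumption: 5-bromo-2,2-dimethyl-1,3-benzodioxole, (+)-MIB and Cy2BH are taken as purchasable.

Step 1
Reactants: 1 D-malic acid; 2 pivalaldehyde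
Product: 3 cis-dioxolanone acid [(2R,4R)-2-tert-butyl-5-oxo-1,3-dioxolan-4-yl]acetic acid
Conditions: 2 (1.5 equiv), TsOH·H2O (cat.), H2SO4 (cat.), pentane, reflux, water separator; recrystallisation
Reagents that add atoms: pivalaldehyde 2, CC(C)(C)C=O
Why: Acid-catalysed acetalisation with azeotropic water removal closes the five-membered ring over the alpha-hydroxy acid unit, and since the reaction is reversible the resident C1 centre steers the new acetal carbon to the less strained cis (2R) isomer, which crystallisation should deliver pure (first half of self-regeneration of stereocentres).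

Step 2
Reactants: 3 cis-dioxolanone acid; 4 allyl bromide
Product: 6 allylated dioxolanone acid [(2R,4R)-4-allyl-2-tert-butyl-5-oxo-1,3-dioxolan-4-yl]acetic acid (allyl trans to tert-butyl), via dilithium enolate 5 (not isolated)
Conditions: LiN(SiMe3)2 (2.2 equiv), THF, −78 °C; 4 (1.5 equiv), −78 → −30 °C; cold 1 M HCl
Reagents that add atoms: allyl bromide 4, C=CCBr
Why: Diastereoselective enolate alkylation (self-regeneration of stereocentres): C1 is flattened in carboxylate-enolate 5 and allyl bromide approaches anti to the tert-butyl group, the face H1 had occupied, so that quaternary C1 forms with overall retention.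

Step 3
Reactants: 6 allylated dioxolanone acid
Product: 8 aldehyde [(2R,4R)-4-allyl-2-tert-butyl-5-oxo-1,3-dioxolan-4-yl]acetaldehyde, via acid chloride 7 (not isolated)
Conditions: (COCl)2 (1.2 equiv), DMF (cat.), CH2Cl2, 0 °C → rt, evaporate; Bu3SnH (1.05 equiv), Pd(PPh3)4 (2 mol %), toluene, rt
Reagents that add atoms: none
Why: Acid chloride formation and zerovalent-palladium-catalysed hydrostannolysis of the acyl chloride stop at the aldehyde oxidation level and, unlike borane or aluminium hydrides, spare the terminal alkene and the dioxolanone.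

Step 4
Reactants: 8 aldehyde; 9 hex-1-yne
Product: 11 allylic alcohol (2R,5R)-5-allyl-2-tert-butyl-5-[(2S,3E)-2-hydroxyoct-3-en-1-yl]-1,3-dioxolan-4-one (C5 is S), via ethylzinc alkoxide 10 (not isolated)
Conditions: 9 (1.6 equiv), Cy2BH (1.5 equiv), toluene, 0 °C → rt; Et2Zn (1.6 equiv), (+)-MIB (5 mol %), −78 °C; 8, −30 → −10 °C; cold 1 M HCl
Reagents that add atoms: hex-1-yne 9, CCCCC#C
Why: Catalytic asymmetric alkenylzinc addition to an aldehyde (alkyne hydroboration, boron-to-zinc exchange, amino-alcohol catalysis): the zinc complex of (+)-MIB should deliver the alkenyl group to the Re face of the C5 carbonyl, its antipode being known for Si-face delivery, which sets 5S under reagent control because quaternary C1 is too remote to bias the carbonyl, and the butyl end of the alkene is irrelevant since ozonolysis removes it.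

Step 5
Reactants: 11 allylic alcohol
Product: 12 O5-tert-butyldimethylsilyl ether of 11 (C1, C5 and acetal carbon unchanged)
Conditions: TBSOTf (1.2 equiv), 2,6-lutidine (2 equiv), CH2Cl2, −78 → 0 °C
Reagents that add atoms: TBSOTf, CC(C)(C)[Si](C)(C)OS(=O)(=O)C(F)(F)F
Why: Silylation with a silyl triflate and a hindered pyridine is fast at low temperature, caps O5 before it can lactonise onto C7, and installs the poorest leaving group that the later ketyl can have next to it.

Step 6
Reactants: 12 silyl ether diene
Product: 14 dialdehyde (2S)-2-(tert-butyldimethylsilyloxy)-3-[(2R,4S)-2-tert-butyl-5-oxo-4-(2-oxoethyl)-1,3-dioxolan-4-yl]propanal (geometry at C1 unchanged; only its descriptor changes), via bis-ozonide 13 (not isolated)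
Conditions: O3, CH2Cl2, −78 °C; PPh3 (2.2 equiv), −78 °C → rt; short silica plug, used at once
Reagents that add atoms: ozone, [O-][O+]=O
Why: Ozonolysis with reductive work-up cleaves both C=C bonds in one operation, the allyl CH becoming the C3 aldehyde and the alkenyl CH the C4 aldehyde, under neutral conditions that should neither epimerise C5 nor eliminate O1.

Step 7
Reactants: 14 dialdehyde
Product: 16 spiro diol: ent-quinic acid 1,7-O-(2,2-dimethylpropylidene) acetal 5-O-TBS ether (1R,3S,4S,5S in quinate numbering; acetal carbon R; O3 and O4 cis to each other and to O1 and trans to O5), via samarium diolate 15 (not isolated)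
Conditions: SmI2 (0.1 M in THF, 2.4 equiv), t-BuOH (2.5 equiv), THF, slow addition of 14 at high dilution, −78 → −20 °C; aq. NaHCO3
Reagents that add atoms: none
Why: Electron transfer from divalent samarium to either formyl group generates a samarium ketyl radical; this radical attacks the other, metal-activated C=O carbon and uptake of a second electron leaves diolate 15, an intramolecular pinacol coupling of the kind established for sugar-derived 1,6-dialdehydes. Ring closure is 6-exo-trig (the oxygen of the attacked C=O stays outside the new cyclohexane) and is favoured by the fully substituted spiro carbon C1 in the tether. C3 and C4 arise together: because one trivalent samarium ion is shared by both oxygens while the C3–C4 bond forms, the two C–O bonds must point to the same face, hence the cis relationship. Which face is decided by C5, since the C4–O dipole and the metal avoid the bulky, electron-rich C5–OSi bond, so the diol should end up trans to O5, on the face of O1, whose acetal oxygen may lend the metal a further contact. Needed are diastereoselectivity (cis, anti to O5) and chemoselectivity (coupling rather than expulsion of silanolate from the C4 ketyl, plain reduction to the open diol, intermolecular coupling or attack on the dioxolanone). These are secured by the poor leaving group on O5, the fast six-ring closure, high dilution, low temperature, t-BuOH as a mild proton source and the absence of HMPA.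

Step 8
Reactants: 16 spiro diol
Product: 17 3,4-O-isopropylidene ketal of 16
Conditions: Me2C(OMe)2 (3 equiv), PPTS (cat.), CH2Cl2, rt
Reagents that add atoms: 2,2-dimethoxypropane, COC(C)(C)OC
Why: Acid-catalysed transketalisation: only the cis-3,4-diol can be bridged by a five-membered isopropylidene ring, so stray trans isomers stay behind as polar diols, and PPTS is too weak to disturb silyl ether or dioxolanone.

Step 9
Reactants: 17 ketal dioxolanone
Product: 18 hydroxy acid 5-O-TBS-3,4-O-isopropylidene-ent-quinic acid (O1–H and C7 acid free)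
Conditions: LiOH (3 equiv), THF/H2O, 0 °C → rt; cold dilute HCl to pH 4
Reagents that add atoms: lithium hydroxide, [Li+].[OH-]
Why: Saponification of an acyl acetal, an activated ester: hydroxide adds to C7, pivalaldehyde is lost, and O1–H and the carboxylic acid are released together while silyl ether, ketal and all stereocentres are inert to base.

Step 10
Reactants: 18 hydroxy acid (one half)
Product: 19 ring B partner: tert-butyl ester of 18 with O1'–H free
Conditions: O-tert-butyl-N,N'-diisopropylisourea (3 equiv), CH2Cl2, rt → 40 °C
Reagents that add atoms: O-tert-butyl-N,N'-diisopropylisourea, CC(C)N=C(NC(C)C)OC(C)(C)C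
Why: Isourea-mediated O-alkylation of the carboxylic acid takes place at the carboxylate oxygen, remote from crowded C1', under nearly neutral conditions that leave the tertiary O1'–H untouched for the coupling.

Step 11
Reactants: 18 hydroxy acid (other half)
Product: 21 ring A partner: 1-O-triethylsilyl-5-O-TBS-3,4-O-isopropylidene-ent-quinic acid, via bis-silyl compound 20 (not isolated)
Conditions: TESOTf (3 equiv), 2,6-lutidine (5 equiv), CH2Cl2, 0 °C → rt; K2CO3, MeOH/THF/H2O, 0 °C; cold dilute HCl to pH 4
Reagents that add atoms: TESOTf, CC[Si](CC)(CC)OS(=O)(=O)C(F)(F)F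
Why: Exhaustive silylation with a silyl triflate covers the tertiary alcohol and the acid, and carbonate-promoted solvolysis then removes only the far more labile silyl ester.

Step 12
Reactants: 21 ring A acid; 19 ring B alcohol
Product: 24 fully protected ring A–ring B ester (C7 to O1'; O1 TES; O5 and O5' TBS; two isopropylidene ketals; C7' tert-butyl ester), via acid chloride 22 (not isolated), via lithium alkoxide 23 (not isolated)
Conditions: 21, Me2C=C(Cl)NMe2 (1.2 equiv), CH2Cl2, 0 °C → rt, evaporate; 19, LiN(SiMe3)2 (1.05 equiv), THF, −78 °C; add 22 in THF, −78 °C → rt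
Reagents that add atoms: none
Why: Acylation of a lithium tert-alkoxide with an acid chloride is the established way to doubly hindered esters: the chloroenamine forms 22 without acid, 22 has no alpha-hydrogen and so cannot give a ketene with the basic alkoxide, and 23 has no ester or silyl group within reach on the O1' face.

Step 13
Reactants: 24 protected ester
Product: 25 triol (O5–H, O5'–H and O1–H free; both ketals and the tert-butyl ester kept)
Conditions: HF·pyridine, pyridine, THF, 0 °C → rt
Reagents that add atoms: none
Why: Fluoride-driven desilylation in a buffered, weakly acidic medium frees O5, O5' and O1 without forming alkoxides, so that lactonisation onto C7 or C7' (both hindered esters of poor leaving groups) should not compete, and ketals and tert-butyl ester are inert.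

Step 14
Reactants: 26 5-bromo-2,2-dimethyl-1,3-benzodioxole; 27 acrylic acid
Product: 28 (E)-3-(2,2-dimethyl-1,3-benzodioxol-5-yl)prop-2-enoic acid (caffeic acid with the catechol as isopropylidene ketal)
Conditions: Pd(OAc)2 (2 mol %), P(o-tol)3 (6 mol %), Et3N (3 equiv), DMF, 100 °C; citric acid work-up
Reagents that add atoms: acrylic acid 27, C=CC(=O)O
Why: Mizoroki–Heck reaction: syn carbopalladation and syn beta-hydride elimination give the E-acrylic acid, and the basic medium preserves the catechol ketal.

Step 15
Reactants: 25 triol; 28 protected caffeic acid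
Product: 29 protected target (caffeate ketals on O5 and O5'; O1–H free)
Conditions: 28 (2.6 equiv), N,N'-diisopropylcarbodiimide (2.8 equiv), DMAP (0.5 equiv), CH2Cl2, 0 °C → rt
Reagents that add atoms: acid 28 (two equivalents), OC(=O)/C=C/c1ccc2OC(C)(C)Oc2c1
Why: Steglich esterification acylates the two secondary alcohols O5 and O5', whereas the tertiary O1–H beside the quaternary ester is too hindered to react, the selectivity known for quinate 1,5-diols.

Step 16
Reactants: 29 protected target
Product: 30 CNP0107948.2 (target)
Conditions: TFA/H2O (9:1), 0 °C → rt; evaporate, reversed-phase chromatography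
Reagents that add atoms: none
Why: Acidolysis: aqueous trifluoroacetic acid hydrolyses the four ketals and cleaves the tert-butyl ester by alkyl–oxygen fission, while the two caffeates and the C7–O1' ester persist because secondary carbons and the carboxyl-bearing C1' do not ionise and acyl migration is slow in acid.

Compound list
1 | D-malic acid, (R)-2-hydroxybutanedioic acid | OC(=O)C[C@@H](O)C(=O)O | starting material
2 | pivalaldehyde | CC(C)(C)C=O | starting material
3 | [(2R,4R)-2-tert-butyl-5-oxo-1,3-dioxolan-4-yl]acetic acid (cis) | OC(=O)C[C@H]1O[C@@H](C(C)(C)C)OC1=O | intermediate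
4 | allyl bromide | C=CCBr | starting material
5 | dilithium carboxylate-enolate of 3 | [Li+].[Li+].[O-]C(=O)CC1=C([O-])O[C@H](C(C)(C)C)O1 | intermediate
6 | [(2R,4R)-4-allyl-2-tert-butyl-5-oxo-1,3-dioxolan-4-yl]acetic acid | OC(=O)C[C@@]1(CC=C)O[C@@H](C(C)(C)C)OC1=O | intermediate
7 | acid chloride of 6 | ClC(=O)C[C@@]1(CC=C)O[C@@H](C(C)(C)C)OC1=O | intermediate
8 | [(2R,4R)-4-allyl-2-tert-butyl-5-oxo-1,3-dioxolan-4-yl]acetaldehyde | O=CC[C@@]1(CC=C)O[C@@H](C(C)(C)C)OC1=O | intermediate
9 | hex-1-yne | CCCCC#C | starting material
10 | ethylzinc alkoxide of 11 | CCCC/C=C/[C@@H](O[Zn]CC)C[C@@]1(CC=C)O[C@@H](C(C)(C)C)OC1=O | intermediate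
11 | (2R,5R)-5-allyl-2-tert-butyl-5-[(2S,3E)-2-hydroxyoct-3-en-1-yl]-1,3-dioxolan-4-one | CCCC/C=C/[C@@H](O)C[C@@]1(CC=C)O[C@@H](C(C)(C)C)OC1=O | intermediate
12 | O5-TBS ether of 11 | CCCC/C=C/[C@@H](O[Si](C)(C)C(C)(C)C)C[C@@]1(CC=C)O[C@@H](C(C)(C)C)OC1=O | intermediate
13 | bis-ozonide (two 1,2,4-trioxolanes) of 12 | CCCCC1OOC(O1)[C@@H](O[Si](C)(C)C(C)(C)C)C[C@@]1(CC2OCOO2)O[C@@H](C(C)(C)C)OC1=O | intermediate
14 | C3,C4-dialdehyde, O5 TBS, O1/C7 as pivalaldehyde dioxolanone (pinacol precursor) | O=C[C@@H](O[Si](C)(C)C(C)(C)C)C[C@@]1(CC=O)O[C@@H](C(C)(C)C)OC1=O | intermediate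
15 | bis(diiodosamarium) diolate of 16 | CC(C)(C)[Si](C)(C)O[C@H]1C[C@]2(O[C@@H](C(C)(C)C)OC2=O)C[C@H](O[Sm](I)I)[C@@H]1O[Sm](I)I | intermediate
16 | ent-quinic acid 1,7-O-(2,2-dimethylpropylidene) acetal 5-O-TBS ether (pinacol product, cis-3,4-diol) | CC(C)(C)[Si](C)(C)O[C@H]1C[C@]2(O[C@@H](C(C)(C)C)OC2=O)C[C@H](O)[C@@H]1O | intermediate
17 | 3,4-O-isopropylidene ketal of 16 | CC(C)(C)[Si](C)(C)O[C@H]1C[C@]2(O[C@@H](C(C)(C)C)OC2=O)C[C@H](O3)[C@@H]1OC3(C)C | intermediate
18 | 5-O-TBS-3,4-O-isopropylidene-ent-quinic acid | CC(C)(C)[Si](C)(C)O[C@H]1C[C@@](O)(C(=O)O)C[C@H](O2)[C@@H]1OC2(C)C | intermediate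
19 | tert-butyl ester of 18 (ring B partner) | CC(C)(C)[Si](C)(C)O[C@H]1C[C@@](O)(C(=O)OC(C)(C)C)C[C@H](O2)[C@@H]1OC2(C)C | intermediate
20 | O1-TES ether TES ester of 18 | CC(C)(C)[Si](C)(C)O[C@H]1C[C@@](O[Si](CC)(CC)CC)(C(=O)O[Si](CC)(CC)CC)C[C@H](O2)[C@@H]1OC2(C)C | intermediate
21 | 1-O-TES-5-O-TBS-3,4-O-isopropylidene-ent-quinic acid (ring A partner) | CC(C)(C)[Si](C)(C)O[C@H]1C[C@@](O[Si](CC)(CC)CC)(C(=O)O)C[C@H](O2)[C@@H]1OC2(C)C | intermediate
22 | acid chloride of 21 | CC(C)(C)[Si](C)(C)O[C@H]1C[C@@](O[Si](CC)(CC)CC)(C(=O)Cl)C[C@H](O2)[C@@H]1OC2(C)C | intermediate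
23 | lithium O1'-alkoxide of 19 | CC(C)(C)[Si](C)(C)O[C@H]1C[C@@]([O-])(C(=O)OC(C)(C)C)C[C@H](O2)[C@@H]1OC2(C)C.[Li+] | intermediate
24 | fully protected ring A–ring B ester | CC(C)(C)[Si](C)(C)O[C@H]1C[C@@](O[Si](CC)(CC)CC)(C(=O)O[C@@]2(C(=O)OC(C)(C)C)C[C@H](O[Si](C)(C)C(C)(C)C)[C@@H](O3)[C@@H](OC3(C)C)C2)C[C@H](O4)[C@@H]1OC4(C)C | intermediate
25 | triol (O1, O5, O5' free) | O[C@H]1C[C@@](O)(C(=O)O[C@@]2(C(=O)OC(C)(C)C)C[C@H](O)[C@@H](O3)[C@@H](OC3(C)C)C2)C[C@H](O4)[C@@H]1OC4(C)C | intermediate
26 | 5-bromo-2,2-dimethyl-1,3-benzodioxole | CC1(C)Oc2ccc(Br)cc2O1 | starting material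
27 | acrylic acid | C=CC(=O)O | starting material
28 | (E)-3-(2,2-dimethyl-1,3-benzodioxol-5-yl)prop-2-enoic acid | OC(=O)/C=C/c1ccc2OC(C)(C)Oc2c1 | intermediate
29 | protected target (four ketals, one tert-butyl ester) | O=C(/C=C/c1ccc2OC(C)(C)Oc2c1)O[C@H]1C[C@@](O)(C(=O)O[C@@]2(C(=O)OC(C)(C)C)C[C@H](OC(=O)/C=C/c3ccc4OC(C)(C)Oc4c3)[C@@H](O5)[C@@H](OC5(C)C)C2)C[C@H](O6)[C@@H]1OC6(C)C | intermediate
30 | CNP0107948.2 | O=C(/C=C/c1ccc(O)c(O)c1)O[C@H]1C[C@@](O)(C(=O)O[C@@]2(C(=O)O)C[C@H](OC(=O)/C=C/c3ccc(O)c(O)c3)[C@@H](O)[C@@H](O)C2)C[C@H](O)[C@@H]1O | target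

Total step count: 16. Longest linear sequence: 14 (steps 1–9, 11, 12, 13, 15, 16).

Steps most likely to fail

1. Step 7.
   - What may go wrong: the C4 ketyl may expel its silyloxy neighbour. Both aldehydes may be reduced without C–C bond formation. O1 may be eliminated from the C3 aldehyde by basic samarium alkoxides. Facial control may be too weak, giving trans or O5-cis diols.
   - Fallback: it sets out from diene 12. Ring-closing metathesis with the second-generation Grubbs catalyst (CH2Cl2, reflux) joins C3 and C4 as an alkene and gives the spiro cyclohexene F1. Upjohn dihydroxylation (OsO4 cat., NMO, acetone/H2O) then adds both oxygens syn from the face anti to the allylic O5 silyl ether. The route is rejoined at diol 16.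

2. Step 12.
   - What may go wrong: acyl transfer between two fully substituted centres may be so slow that silyl transfer to the alkoxide or survival of unreacted chloride until work-up takes over.
   - Fallback: it sets out from ketal 17 and acid chloride 22.
     - Bu4NF in THF desilylates O5 of 17. O5 closes onto the activated C7 with loss of pivalaldehyde and gives the bicyclic ent-3,4-O-isopropylidene-1,5-quinide F2. Its bridgehead O1'–H is tied back and exposed.
     - DMAP-catalysed acylation with 22 in pyridine, the known way to 1-O-acyl quinides, gives the lactone ester F3.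
     - LiOH at 0 °C opens only the strained lactone to the hydroxy acid F4.
     - The isourea of step 10 gives the tert-butyl ester F5.
     - HF·pyridine then rejoins the route at triol 25.

3. Step 4.
   - What may go wrong: an uncatalysed or chelate-driven background addition may erode the facial selectivity. Ethyl transfer may compete. The alkoxide may lactonise onto C7 with loss of the acetal.
   - Fallback: it sets out from acid chloride 7. Stille coupling with tributyl[(E)-hex-1-enyl]stannane and Pd(PPh3)4 gives the enone F6. Corey–Bakshi–Shibata reduction follows, using the (R)-methyl oxazaborolidine and catecholborane in toluene at −78 °C, with the alkenyl group acting as the larger substituent. This sets 5S through a non-nucleophilic borate and rejoins the route at alcohol 11.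

Further compounds
F1 | step 7 | spiro cyclohexene (C3=C4), O5 TBS, O1/C7 pivalaldehyde dioxolanone | CC(C)(C)[Si](C)(C)O[C@H]1C[C@]2(O[C@@H](C(C)(C)C)OC2=O)CC=C1
F2 | step 12 | ent-3,4-O-isopropylidene-1,5-quinide | O=C1O[C@H]2C[C@]1(O)C[C@H](O3)[C@@H]2OC3(C)C
F3 | step 12 | 1'-O-acyl quinide (ring A acyl group of 21 on O1' of F2) | CC(C)(C)[Si](C)(C)O[C@H]1C[C@@](O[Si](CC)(CC)CC)(C(=O)O[C@@]2(C3=O)C[C@H](O3)[C@@H](O4)[C@@H](OC4(C)C)C2)C[C@H](O5)[C@@H]1OC5(C)C
F4 | step 12 | ring-opened hydroxy acid (C7' acid, O5'–H free) | CC(C)(C)[Si](C)(C)O[C@H]1C[C@@](O[Si](CC)(CC)CC)(C(=O)O[C@@]2(C(=O)O)C[C@H](O)[C@@H](O3)[C@@H](OC3(C)C)C2)C[C@H](O4)[C@@H]1OC4(C)C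
F5 | step 12 | tert-butyl ester of F4 | CC(C)(C)[Si](C)(C)O[C@H]1C[C@@](O[Si](CC)(CC)CC)(C(=O)O[C@@]2(C(=O)OC(C)(C)C)C[C@H](O)[C@@H](O3)[C@@H](OC3(C)C)C2)C[C@H](O4)[C@@H]1OC4(C)C
F6 | step 4 | (E)-enone, C5 ketone bearing hex-1-enyl | CCCC/C=C/C(=O)C[C@@]1(CC=C)O[C@@H](C(C)(C)C)OC1=O
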